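The route rests on disconnecting C9–C11 and C1–C10 (drimane numbering) from a ring B cyclohexenone. The feature exploited is that C9 and quaternary C10 are neighbours in ring B beside C8, whose exocyclic methylene can be carried as a silyloxy stereocentre. In one operation a copper-catalysed silylmethyl Grignard addition should install C11 at C9 anti to the C8 oxygen, and the resulting C10 enolate should be trapped by an α-silyl vinyl ketone anti to the new C9 group. This sets both stereocentres and delivers every ring A carbon except one C4 methyl. The precursor is (S)-4-silyloxy-2-methylcyclohexenone 5, reached in four steps from a commercial ketone.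

Key step: step 7

Convention: bicyclic compounds are described in drimane numbering (ring A = C1–C5 and C10; ring B = C5–C10; C11 = CH2 on C9; C12 = carbon on C8); "syn" and "anti" refer to the face of the C10 methyl group, and the SMILES give the absolute configuration.

Assumption: lithium (R,R)-bis(1-phenylethyl)amide is taken to discriminate the enantiotopic α-protons of 1 in the same sense as for 4-tert-butylcyclohexanone, giving the (S)-enol ether; should the opposite sense be found, the (S,S)-amide is used.

Step 1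
Reactants: 1 4-(tert-butyldimethylsilyloxy)cyclohexanone
Product: 2 (S)-4-(tert-butyldimethylsilyloxy)-1-(trimethylsilyloxy)cyclohexene
Conditions: (R,R)-bis(1-phenylethyl)amine, n-BuLi, LiCl, THF, −78 °C; TMSCl then 1 (internal quench), −78 °C
Reagents that add atoms: chlorotrimethylsilane, C[Si](C)(C)Cl
Why: Enantioselective deprotonation of a prochiral 4-substituted cyclohexanone by a C2-symmetric chiral lithium amide with in situ silylation should set the future C8 stereocentre by choice between the two enantiotopic axial α-protons; any shortfall in enantiomeric purity is to be removed by recrystallising a later crystalline intermediate such as 16 or 20.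

Step 2
Reactants: 2 (S)-4-(tert-butyldimethylsilyloxy)-1-(trimethylsilyloxy)cyclohexene
Product: 3 (S)-4-(tert-butyldimethylsilyloxy)cyclohex-2-en-1-one
Conditions: Pd(OAc)2 (10 mol %), O2 (1 atm), DMSO, rt
Reagents that add atoms: none
Why: Saegusa–Ito oxidation of the silyl enol ether places the double bond on the side fixed in step 1 and does not touch the silyloxy stereocentre.

Step 3
Reactants: 3 (S)-4-(tert-butyldimethylsilyloxy)cyclohex-2-en-1-one
Product: 4 (S)-4-(tert-butyldimethylsilyloxy)-2-iodocyclohex-2-en-1-one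
Conditions: I2, pyridine, CH2Cl2, 0 °C → rt
Reagents that add atoms: iodine, II
Why: α-Iodination of an enone by the pyridine-mediated addition–elimination (Johnson) protocol is routine for 4-silyloxy enones and leaves the γ-stereocentre alone.

Step 4
Reactants: 4 (S)-4-(tert-butyldimethylsilyloxy)-2-iodocyclohex-2-en-1-one
Product: 5 (S)-4-(tert-butyldimethylsilyloxy)-2-methylcyclohex-2-en-1-one
Conditions: MeZnCl (2 M in THF), Pd(PPh3)4 (5 mol %), THF, 0 °C → rt
Reagents that add atoms: methylzinc chloride, C[Zn]Cl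
Why: Negishi cross-coupling of an α-iodoenone runs under neutral conditions, so base-induced loss of the γ-silyloxy group is avoided.

Step 5
Reactants: 6 (chloromethyl)(isopropoxy)dimethylsilane
Product: 7 [(isopropoxydimethylsilyl)methyl]magnesium chloride
Conditions: Mg, BrCH2CH2Br (cat.), THF, reflux → rt
Reagents that add atoms: magnesium, [Mg]
Why: Grignard formation from the α-chloromethylsilane gives the standard hydroxymethyl anion equivalent for later Tamao oxidation.

Step 6
Reactants: 8 (1-bromovinyl)trimethylsilane; 9 N-methoxy-N-methylpropanamide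
Product: 11 2-(trimethylsilyl)pent-1-en-3-one, via 1-(trimethylsilyl)vinylmagnesium bromide 10 (not isolated)
Conditions: Mg, THF, reflux; then 9, THF, 0 °C → rt; cold 1 M HCl
Reagents that add atoms: none
Why: Weinreb ketone synthesis: the chelated tetrahedral adduct releases the α-silyl enone only on work-up, so the Grignard reagent cannot add to the product.

Step 7
Reactants: 5 (S)-4-(tert-butyldimethylsilyloxy)-2-methylcyclohex-2-en-1-one; 7 [(isopropoxydimethylsilyl)methyl]magnesium chloride; 11 2-(trimethylsilyl)pent-1-en-3-one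
Product: 14 (2S,3S,4S)-4-(tert-butyldimethylsilyloxy)-3-{[isopropoxy(dimethyl)silyl]methyl}-2-methyl-2-(3-oxopentyl)cyclohexan-1-one, via chloromagnesium enolate 12 (not isolated), via alpha-silyl diketone 13 (not isolated)
Conditions: 7 (1.3 equiv), CuI (10 mol %), THF, −78 → −30 °C; 11 (1.5 equiv), −78 → −20 °C; aq NH4Cl; then i-PrONa (0.2 equiv), i-PrOH, 0 °C
Reagents that add atoms: none
Why: CuI and 7 should form a silylmethyl copper species that adds 1,4 to C9 of 5 and leaves the regiodefined chloromagnesium enolate 12, whose C10 carbon then attacks the unsubstituted terminus of 11 to give a silyl-stabilised enolate that is protonated to 13 and protodesilylated by isopropoxide in isopropanol (degenerate alkoxy exchange keeps the Si–Oi-Pr group). The closest known reaction type is copper-mediated conjugate addition with enolate trapping by an α-silyl vinyl ketone, combined with the copper-catalysed addition of the Tamao silylmethyl Grignard reagent to enones. No ring is closed. C9 is controlled by the C8 silyloxy group, which sits pseudoaxial in the enone half-chair and sends the copper reagent to the opposite face; C10 is controlled by the new C9 substituent, which is pseudoaxial in the enolate (allylic strain with the C10 methyl) and blocks its own face, so the acceptor enters axially trans to it and the methyl ends up cis to CH2Si. The step needs 1,4- over 1,2-addition (copper catalysis), C-alkylation at the tetrasubstituted enolate carbon without enolate equilibration or acceptor polymerisation (the α-silyl group of 11 makes the adduct anion hindered and non-basic), and two facial selections that both derive from the single C8 stereocentre of 5.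

Step 8
Reactants: 14 (2S,3S,4S)-4-(tert-butyldimethylsilyloxy)-3-{[isopropoxy(dimethyl)silyl]methyl}-2-methyl-2-(3-oxopentyl)cyclohexan-1-one
Product: 15 8-(tert-butyldimethylsilyloxy)-9-{[isopropoxy(dimethyl)silyl]methyl}-4,10-dimethyl-Δ4-octalin-3-one
Conditions: i-PrONa, i-PrOH, 60 °C
Reagents that add atoms: none
Why: Intramolecular aldol condensation (second stage of a Robinson annulation): the ethyl ketone enolate attacks the C5 ketone in a 6-(enolendo)-exo-trig closure and dehydration gives the tetrasubstituted enone; isopropoxide keeps the alkoxysilane unchanged and no stereocentre lies α to a carbonyl.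

Step 9
Reactants: 15 8-(tert-butyldimethylsilyloxy)-9-{[isopropoxy(dimethyl)silyl]methyl}-4,10-dimethyl-Δ4-octalin-3-one
Product: 16 8-(tert-butyldimethylsilyloxy)-9-(hydroxymethyl)-4,10-dimethyl-Δ4-octalin-3-one
Conditions: 30% H2O2, KF, KHCO3, THF/MeOH (1:1), rt
Reagents that add atoms: hydrogen peroxide, OO
Why: Tamao oxidation converts the C–Si bond into C–OH with retention; bicarbonate-buffered peroxide should spare the hindered tetrasubstituted enone and the secondary TBS ether.

Step 10
Reactants: 16 8-(tert-butyldimethylsilyloxy)-9-(hydroxymethyl)-4,10-dimethyl-Δ4-octalin-3-one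
Product: 17 8-(tert-butyldimethylsilyloxy)-9-[(tert-butyldiphenylsilyloxy)methyl]-4,10-dimethyl-Δ4-octalin-3-one
Conditions: TBDPSCl, imidazole, DMF, rt
Reagents that add atoms: tert-butyl(chloro)diphenylsilane, CC(C)(C)[Si](Cl)(c1ccccc1)c1ccccc1
Why: Silylation of the primary alcohol gives an acid-stable ether, so that the C8 TBS ether can later be removed in its presence.

Step 11
Reactants: 17 8-(tert-butyldimethylsilyloxy)-9-[(tert-butyldiphenylsilyloxy)methyl]-4,10-dimethyl-Δ4-octalin-3-one
Product: 19 8-(tert-butyldimethylsilyloxy)-9-[(tert-butyldiphenylsilyloxy)methyl]-4,4,10-trimethyl-trans-decalin-3-one, via lithium enolate 18 (not isolated)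
Conditions: Li (2.2 equiv), NH3(l)/THF, t-BuOH (1.0 equiv), −78 °C; MeI (excess), −78 → −33 °C; NH4Cl
Reagents that add atoms: iodomethane, CI
Why: Stork reductive alkylation: dissolving-metal reduction of the enone with axial protonation at C5 anti to the C10 methyl should give the trans-fused C3–C4 lithium enolate regiospecifically, which is C-methylated at C4; stoichiometric lithium at −78 °C should spare the silyl ethers.

Step 12
Reactants: 19 8-(tert-butyldimethylsilyloxy)-9-[(tert-butyldiphenylsilyloxy)methyl]-4,4,10-trimethyl-trans-decalin-3-one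
Product: 20 8-(tert-butyldimethylsilyloxy)-9-[(tert-butyldiphenylsilyloxy)methyl]-4,4,10-trimethyl-trans-decalin-3-ol
Conditions: NaBH4, MeOH/THF, 0 °C
Reagents that add atoms: none
Why: Borohydride reduction of a 4,4-dimethyl-3-oxo trans-decalin proceeds by axial hydride delivery on the face anti to the C10 methyl and should give the equatorial C3 alcohol syn to that methyl.

Step 13
Reactants: 20 8-(tert-butyldimethylsilyloxy)-9-[(tert-butyldiphenylsilyloxy)methyl]-4,4,10-trimethyl-trans-decalin-3-ol
Product: 21 8-(tert-butyldimethylsilyloxy)-3-(tert-butyldiphenylsilyloxy)-9-[(tert-butyldiphenylsilyloxy)methyl]-4,4,10-trimethyl-trans-decalin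
Conditions: TBDPSCl, imidazole, DMAP, DMF, 60 °C
Reagents that add atoms: tert-butyl(chloro)diphenylsilane, CC(C)(C)[Si](Cl)(c1ccccc1)c1ccccc1
Why: Forced silylation of the hindered equatorial alcohol next to the gem-dimethyl carbon (standard for such neopentyl-type secondary alcohols) leaves the TBS ether as the only acid-labile group and needs no ester that would interfere with the later enolate and titanium steps.

Step 14
Reactants: 21 8-(tert-butyldimethylsilyloxy)-3-(tert-butyldiphenylsilyloxy)-9-[(tert-butyldiphenylsilyloxy)methyl]-4,4,10-trimethyl-trans-decalin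
Product: 22 3-(tert-butyldiphenylsilyloxy)-9-[(tert-butyldiphenylsilyloxy)methyl]-4,4,10-trimethyl-trans-decalin-8-ol
Conditions: CSA (0.2 equiv), MeOH/CH2Cl2 (1:1), 0 °C → rt
Reagents that add atoms: none
Why: Acid-catalysed methanolysis distinguishes silyl ethers by acid lability, a TBS ether being cleaved about two orders of magnitude faster than TBDPS ethers.

Step 15
Reactants: 22 3-(tert-butyldiphenylsilyloxy)-9-[(tert-butyldiphenylsilyloxy)methyl]-4,4,10-trimethyl-trans-decalin-8-ol
Product: 23 3-(tert-butyldiphenylsilyloxy)-9-[(tert-butyldiphenylsilyloxy)methyl]-4,4,10-trimethyl-trans-decalin-8-one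
Conditions: Dess–Martin periodinane, CH2Cl2, rt
Reagents that add atoms: none
Why: Dess–Martin oxidation under near-neutral conditions should give the C8 ketone without β-elimination of the C11 silyloxy group; the C9 substituent is equatorial and thus already in its stable configuration.

Step 16
Reactants: 23 3-(tert-butyldiphenylsilyloxy)-9-[(tert-butyldiphenylsilyloxy)methyl]-4,4,10-trimethyl-trans-decalin-8-one
Product: 25 3-(tert-butyldiphenylsilyloxy)-9-[(tert-butyldiphenylsilyloxy)methyl]-4,4,10-trimethyl-Δ6-octalin-8-one, via trimethylsilyl enol ether 24 (not isolated)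
Conditions: LiN(i-Pr)2 (LDA), TMSCl, THF, −78 °C; then Pd(OAc)2 (1.1 equiv), MeCN, rt
Reagents that add atoms: none
Why: Kinetic deprotonation at the C7 methylene (the C9 methine is hindered by quaternary C10) with in situ silylation, followed by Saegusa–Ito oxidation, should introduce the C6=C7 double bond without touching C5 or C9.

Step 17
Reactants: 25 3-(tert-butyldiphenylsilyloxy)-9-[(tert-butyldiphenylsilyloxy)methyl]-4,4,10-trimethyl-Δ6-octalin-8-one
Product: 26 3-(tert-butyldiphenylsilyloxy)-9-[(tert-butyldiphenylsilyloxy)methyl]-4,4,10-trimethyl-8-methylidene-Δ6-octalin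
Conditions: Cp2TiMe2, toluene/THF, 65 °C, dark
Reagents that add atoms: dimethyltitanocene, [CH3-].[CH3-].[Ti+4].c1cc[cH-]c1.c1cc[cH-]c1
Why: Petasis methylenation through Cp2Ti=CH2 is non-basic, so the enolisable enone should be converted 1,2 into the exocyclic diene without epimerisation at C9 or elimination of the C11 silyloxy group.

Step 18
Reactants: 26 3-(tert-butyldiphenylsilyloxy)-9-[(tert-butyldiphenylsilyloxy)methyl]-4,4,10-trimethyl-8-methylidene-Δ6-octalin
Product: 27 9-(hydroxymethyl)-4,4,10-trimethyl-8-methylidene-Δ6-octalin-3-ol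
Conditions: TBAF, THF, rt → 55 °C
Reagents that add atoms: none
Why: Fluoride-mediated desilylation removes both TBDPS ethers (the hindered C3 ether on warming) under non-acidic conditions that should not isomerise the exocyclic diene.

Step 19
Reactants: 27 9-(hydroxymethyl)-4,4,10-trimethyl-8-methylidene-Δ6-octalin-3-ol; 28 umbelliferone
Product: 29 7-{[(1R,4aS,6R,8aR)-6-hydroxy-5,5,8a-trimethyl-2-methylidene-1,2,4a,5,6,7,8,8a-octahydronaphthalen-1-yl]methoxy}-2H-chromen-2-one
Conditions: PPh3, DIAD, THF, 0 °C → rt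
Reagents that add atoms: none
Why: Mitsunobu etherification with the acidic phenol should take place only at the primary C11 alcohol, because the equatorial C3 alcohol beside the gem-dimethyl carbon is too hindered to be displaced; no stereocentre is involved.

Compound list
1 | 4-(tert-butyldimethylsilyloxy)cyclohexanone | O=C1CCC(CC1)O[Si](C)(C)C(C)(C)C | starting material
2 | (S)-4-(tert-butyldimethylsilyloxy)-1-(trimethylsilyloxy)cyclohexene | C[Si](C)(C)OC1=CC[C@@H](O[Si](C)(C)C(C)(C)C)CC1 | intermediate
3 | (S)-4-(tert-butyldimethylsilyloxy)cyclohex-2-en-1-one | O=C1C=C[C@@H](O[Si](C)(C)C(C)(C)C)CC1 | intermediate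
4 | (S)-4-(tert-butyldimethylsilyloxy)-2-iodocyclohex-2-en-1-one | O=C1C(I)=C[C@@H](O[Si](C)(C)C(C)(C)C)CC1 | intermediate
5 | (S)-4-(tert-butyldimethylsilyloxy)-2-methylcyclohex-2-en-1-one | CC1=C[C@@H](O[Si](C)(C)C(C)(C)C)CCC1=O | intermediate
6 | (chloromethyl)(isopropoxy)dimethylsilane | CC(C)O[Si](C)(C)CCl | starting material
7 | [(isopropoxydimethylsilyl)methyl]magnesium chloride | CC(C)O[Si](C)(C)C[Mg]Cl | intermediate
8 | (1-bromovinyl)trimethylsilane | C=C(Br)[Si](C)(C)C | starting material
9 | N-methoxy-N-methylpropanamide | CCC(=O)N(C)OC | starting material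
10 | 1-(trimethylsilyl)vinylmagnesium bromide | C=C([Mg]Br)[Si](C)(C)C | intermediate
11 | 2-(trimethylsilyl)pent-1-en-3-one | CCC(=O)C(=C)[Si](C)(C)C | intermediate
12 | chloromagnesium (3S,4S)-4-(tert-butyldimethylsilyloxy)-3-{[isopropoxy(dimethyl)silyl]methyl}-2-methylcyclohex-1-en-1-olate | CC1=C(O[Mg]Cl)CC[C@H](O[Si](C)(C)C(C)(C)C)[C@H]1C[Si](C)(C)OC(C)C | intermediate
13 | (2S,3S,4S)-4-(tert-butyldimethylsilyloxy)-3-{[isopropoxy(dimethyl)silyl]methyl}-2-methyl-2-[3-oxo-2-(trimethylsilyl)pentyl]cyclohexan-1-one, both epimers at the silyl-bearing carbon | CCC(=O)C(C[C@]1(C)C(=O)CC[C@H](O[Si](C)(C)C(C)(C)C)[C@H]1C[Si](C)(C)OC(C)C)[Si](C)(C)C | intermediate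
14 | (2S,3S,4S)-4-(tert-butyldimethylsilyloxy)-3-{[isopropoxy(dimethyl)silyl]methyl}-2-methyl-2-(3-oxopentyl)cyclohexan-1-one (silyloxy, silylmethyl and oxopentyl groups all trans) | CCC(=O)CC[C@]1(C)C(=O)CC[C@H](O[Si](C)(C)C(C)(C)C)[C@H]1C[Si](C)(C)OC(C)C | intermediate
15 | 8-(tert-butyldimethylsilyloxy)-9-{[isopropoxy(dimethyl)silyl]methyl}-4,10-dimethyl-Δ4-octalin-3-one; C8–O anti, C9–CH2 syn | CC1=C2CC[C@H](O[Si](C)(C)C(C)(C)C)[C@@H](C[Si](C)(C)OC(C)C)[C@]2(C)CCC1=O | intermediate
16 | 8-(tert-butyldimethylsilyloxy)-9-(hydroxymethyl)-4,10-dimethyl-Δ4-octalin-3-one; C8–O anti, C9–CH2 syn | CC1=C2CC[C@H](O[Si](C)(C)C(C)(C)C)[C@@H](CO)[C@]2(C)CCC1=O | intermediate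
17 | 8-(tert-butyldimethylsilyloxy)-9-[(tert-butyldiphenylsilyloxy)methyl]-4,10-dimethyl-Δ4-octalin-3-one; C8–O anti, C9–CH2 syn | CC1=C2CC[C@H](O[Si](C)(C)C(C)(C)C)[C@@H](CO[Si](c3ccccc3)(c3ccccc3)C(C)(C)C)[C@]2(C)CCC1=O | intermediate
18 | lithium C3–C4 enolate of the trans-fused 4,10-dimethyl-decalin-3-one bearing C8–OTBS (anti) and C9–CH2OTBDPS (syn); C5–H anti | CC(C)(C)[Si](C)(C)O[C@H]1CC[C@@H]2C(C)=C(O[Li])CC[C@@]2(C)[C@@H]1CO[Si](c1ccccc1)(c1ccccc1)C(C)(C)C | intermediate
19 | 8-(tert-butyldimethylsilyloxy)-9-[(tert-butyldiphenylsilyloxy)methyl]-4,4,10-trimethyl-trans-decalin-3-one; C5–H and C8–O anti, C9–CH2 syn | CC(C)(C)[Si](C)(C)O[C@H]1CC[C@@H]2C(C)(C)C(=O)CC[C@@]2(C)[C@@H]1CO[Si](c1ccccc1)(c1ccccc1)C(C)(C)C | intermediate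
20 | 8-(tert-butyldimethylsilyloxy)-9-[(tert-butyldiphenylsilyloxy)methyl]-4,4,10-trimethyl-trans-decalin-3-ol; C3–OH equatorial and syn, C5–H and C8–O anti, C9–CH2 syn | CC(C)(C)[Si](C)(C)O[C@H]1CC[C@@H]2C(C)(C)[C@H](O)CC[C@@]2(C)[C@@H]1CO[Si](c1ccccc1)(c1ccccc1)C(C)(C)C | intermediate
21 | 8-(tert-butyldimethylsilyloxy)-3-(tert-butyldiphenylsilyloxy)-9-[(tert-butyldiphenylsilyloxy)methyl]-4,4,10-trimethyl-trans-decalin; C3–O and C9–CH2 syn, C5–H and C8–O anti | CC(C)(C)[Si](C)(C)O[C@H]1CC[C@@H]2C(C)(C)[C@H](O[Si](c3ccccc3)(c3ccccc3)C(C)(C)C)CC[C@@]2(C)[C@@H]1CO[Si](c1ccccc1)(c1ccccc1)C(C)(C)C | intermediate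
22 | 3-(tert-butyldiphenylsilyloxy)-9-[(tert-butyldiphenylsilyloxy)methyl]-4,4,10-trimethyl-trans-decalin-8-ol; C3–O and C9–CH2 syn, C5–H and C8–OH anti | O[C@H]1CC[C@@H]2C(C)(C)[C@H](O[Si](c3ccccc3)(c3ccccc3)C(C)(C)C)CC[C@@]2(C)[C@@H]1CO[Si](c1ccccc1)(c1ccccc1)C(C)(C)C | intermediate
23 | 3-(tert-butyldiphenylsilyloxy)-9-[(tert-butyldiphenylsilyloxy)methyl]-4,4,10-trimethyl-trans-decalin-8-one; C3–O and C9–CH2 syn, C5–H anti | O=C1CC[C@@H]2C(C)(C)[C@H](O[Si](c3ccccc3)(c3ccccc3)C(C)(C)C)CC[C@@]2(C)[C@@H]1CO[Si](c1ccccc1)(c1ccccc1)C(C)(C)C | intermediate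
24 | C7=C8 trimethylsilyl enol ether of 23 | C[Si](C)(C)OC1=CC[C@@H]2C(C)(C)[C@H](O[Si](c3ccccc3)(c3ccccc3)C(C)(C)C)CC[C@@]2(C)[C@@H]1CO[Si](c1ccccc1)(c1ccccc1)C(C)(C)C | intermediate
25 | 3-(tert-butyldiphenylsilyloxy)-9-[(tert-butyldiphenylsilyloxy)methyl]-4,4,10-trimethyl-Δ6-octalin-8-one; C3–O and C9–CH2 syn, C5–H anti | O=C1C=C[C@@H]2C(C)(C)[C@H](O[Si](c3ccccc3)(c3ccccc3)C(C)(C)C)CC[C@@]2(C)[C@@H]1CO[Si](c1ccccc1)(c1ccccc1)C(C)(C)C | intermediate
26 | 3-(tert-butyldiphenylsilyloxy)-9-[(tert-butyldiphenylsilyloxy)methyl]-4,4,10-trimethyl-8-methylidene-Δ6-octalin; C3–O and C9–CH2 syn, C5–H anti | C=C1C=C[C@@H]2C(C)(C)[C@H](O[Si](c3ccccc3)(c3ccccc3)C(C)(C)C)CC[C@@]2(C)[C@@H]1CO[Si](c1ccccc1)(c1ccccc1)C(C)(C)C | intermediate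
27 | 9-(hydroxymethyl)-4,4,10-trimethyl-8-methylidene-Δ6-octalin-3-ol, (3R,5S,9R,10R); C3–OH and C9–CH2OH syn, C5–H anti | C=C1C=C[C@@H]2C(C)(C)[C@H](O)CC[C@@]2(C)[C@@H]1CO | intermediate
28 | umbelliferone (7-hydroxy-2H-chromen-2-one) | O=c1ccc2ccc(O)cc2o1 | starting material
29 | 7-{[(1R,4aS,6R,8aR)-6-hydroxy-5,5,8a-trimethyl-2-methylidene-1,2,4a,5,6,7,8,8a-octahydronaphthalen-1-yl]methoxy}-2H-chromen-2-one (3R,5S,9R,10R in drimane numbering) | C=C1C=C[C@@H]2C(C)(C)[C@H](O)CC[C@@]2(C)[C@@H]1COc1ccc2ccc(=O)oc2c1 | target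

Total step count: 19. Longest linear sequence: 17 steps (steps 1–4 and 7–19, from 1 to 29); steps 5 and 6 are one-step side branches.

Steps most likely to fail

Step 7. The facial selectivity of the Michael stage may erode, the magnesium enolate may be quenched by proton transfer from the acceptor, or the acceptor may oligomerise. The fallback sets out from 5 and 7. The copper-catalysed conjugate addition is run with TMSCl present (CuI cat., THF, −78 °C; Et3N work-up), so that the enolate is isolated as the trimethylsilyl enol ether F1. This is joined to commercial ethyl vinyl ketone in a Mukaiyama–Michael addition (Sc(OTf)3 cat., CH2Cl2, −78 °C; aqueous work-up). The same C1–C10 bond forms under Lewis-acid activation, again anti to the C9 substituent, and the route is rejoined at 14.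

Step 19. Displacement at the β-branched C11 oxyphosphonium ion may be slow, which would leave room for elimination toward the diene or alkylation of the hydrazide by-product. The fallback sets out from 27. Selective sulfonylation of the primary alcohol (MsCl, Et3N, CH2Cl2, −20 °C) should give the C11 methanesulfonate F2. Williamson displacement with umbelliferone 28 (Cs2CO3, DMF, 60 °C) then leads to 29.

Step 11. The ketone may be over-reduced, the aryl silyl ether may be damaged reductively, or the enolate may be protonated before it is methylated. The fallback sets out from 17. Deconjugative methylation (KOt-Bu, MeI, t-BuOH/THF, rt) should give the 4,4-dimethyl-Δ5-octalin-3-one F3. Hydrogenation (H2, Pd/C, EtOAc) from the face anti to the C10 methyl then installs the trans C5 hydrogen and rejoins the route at 19.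

Further compounds
F1 | step 7 | trimethylsilyl enol ether: tert-butyl{[(1S,2S)-2-{[isopropoxy(dimethyl)silyl]methyl}-3-methyl-4-(trimethylsilyloxy)cyclohex-3-en-1-yl]oxy}dimethylsilane | CC1=C(O[Si](C)(C)C)CC[C@H](O[Si](C)(C)C(C)(C)C)[C@H]1C[Si](C)(C)OC(C)C
F2 | step 19 | C11 methanesulfonate of diol 27 | C=C1C=C[C@@H]2C(C)(C)[C@H](O)CC[C@@]2(C)[C@@H]1COS(C)(=O)=O
F3 | step 11 | 8-(tert-butyldimethylsilyloxy)-9-[(tert-butyldiphenylsilyloxy)methyl]-4,4,10-trimethyl-Δ5-octalin-3-one | CC(C)(C)[Si](C)(C)O[C@H]1CC=C2C(C)(C)C(=O)CC[C@@]2(C)[C@@H]1CO[Si](c1ccccc1)(c1ccccc1)C(C)(C)C
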